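**Plan**
- Retrosynthesis first removes the three O-protecting groups and the C8 ketone oxygen (carried as a 1,1-disubstituted alkene), then cuts the lactone bond O1–C2 and, in the same operation, ring A at C8–C8a, C6–C7 and C4a–C8a.
- This leaves a 4-alkyl-3-ethoxycyclobutenone holding C2, C3, C4, C4a, C5, C6 and C8a, and a triisopropylsiloxy enyne holding C7, C8 and the acyl chain.
- Enabling feature: ring A is pentasubstituted, with the C8a oxygen (O1) lying between the acyl-bearing C8 and the C4a side chain and further oxygens on C5 and C7, which is exactly the pattern a vinylketene/ynol ether benzannulation lays down.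
- Forward: prochiral 3-phenylglutaric anhydride is opened to the hemiester, converted to the ketene and joined with ethoxyacetylene; 4-(4-methoxyphenyl)butan-2-one is taken through its enol triflate and enyne to the siloxyalkyne.
- The two halves are fused thermally, ring A forming first and the lactone ring second in one flask; alkene cleavage, desilylation and ether cleavage then finish the target.
- Stereochemistry: the single stereocentre C4 (R) is set in the cinchona-catalysed methanolysis of the anhydride and is never a reacting centre afterwards.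

Key step: step 8

Assumption: the quinine-derived sulfonamide catalyst is taken to deliver the (R)-hemiester; should its sense of induction be the opposite, the quinidine-derived pseudoenantiomer is used and nothing downstream changes.

**Route**

Step 1
Reactants: 1 3-phenylglutaric anhydride
Product: 2 (3R)-5-methoxy-5-oxo-3-phenylpentanoic acid
Conditions: MeOH (10 equiv), 9-amino-9-deoxy-epi-quinine 3,5-bis(trifluoromethyl)benzenesulfonamide (10 mol%), MTBE, −20 °C
Reagents that add atoms: methanol, CO
Why: In this desymmetrising alcoholysis of a prochiral cyclic anhydride the quinuclidine nitrogen activates methanol as a general base while the sulfonamide N–H binds one of the two enantiotopic carbonyls, which sets the future C4 stereocentre with the acid arm destined to become C4a–C8a.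

Step 2
Reactants: 2 (3R)-5-methoxy-5-oxo-3-phenylpentanoic acid
Product: 3 methyl (3S)-5-chloro-5-oxo-3-phenylpentanoate
Conditions: (COCl)2, DMF (cat.), CH2Cl2, 0 °C → rt; evaporate, use crude at once
Reagents that add atoms: oxalyl chloride, O=C(Cl)C(=O)Cl
Why: Vilsmeier-type acid chloride formation under cold, neutral conditions should leave the stereocentre untouched (the descriptor changes only through the priority rules), and immediate use avoids interchange of the ester and acid chloride termini.

Step 3
Reactants: 3 methyl (3S)-5-chloro-5-oxo-3-phenylpentanoate; 4 ethoxyacetylene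
Product: 6 methyl (3S)-3-(2-ethoxy-4-oxocyclobut-2-en-1-yl)-3-phenylpropanoate (both ring epimers), via ketene 5 (not isolated)
Conditions: 4 (3 equiv), Et3N (slow addition), Et2O, 0 °C → rt
Reagents that add atoms: none
Why: Dehydrochlorination gives aldoketene 5, which excess ethoxyacetylene should trap in a ketene–ynol ether (2+2) cycloaddition in which the nucleophilic terminal alkyne carbon bonds to the ketene carbonyl carbon, placing ethoxy on ring C3 next to the side-chain carbon; the new ring stereocentre is uncontrolled and irrelevant because it later becomes aromatic C4a.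

Step 4
Reactants: 7 4-(4-methoxyphenyl)butan-2-one
Product: 9 4-(4-methoxyphenyl)but-1-en-2-yl trifluoromethanesulfonate, via lithium enolate 8 (not isolated)
Conditions: LiN(iPr)2, THF, −78 °C; PhNTf2, −78 → 0 °C
Reagents that add atoms: N-phenylbis(trifluoromethanesulfonimide), O=S(=O)(N(c1ccccc1)S(=O)(=O)C(F)(F)F)C(F)(F)F
Why: Kinetic deprotonation of the methyl ketone by the hindered amide at low temperature should give the less substituted enolate, which is O-sulfonylated in a standard enol triflate formation.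

Step 5
Reactants: 9 4-(4-methoxyphenyl)but-1-en-2-yl trifluoromethanesulfonate; 10 ethynyltrimethylsilane
Product: 11 [5-(4-methoxyphenyl)-3-methylidenepent-1-yn-1-yl]trimethylsilane
Conditions: PdCl2(PPh3)2 (cat.), CuI (cat.), Et3N, THF, rt
Reagents that add atoms: none
Why: Sonogashira coupling of an alkenyl triflate (oxidative addition to zerovalent palladium formed in situ, transmetallation from the copper acetylide, reductive elimination) is routine for 2-alkyl enol triflates and should retain the alkene position.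

Step 6
Reactants: 11 [5-(4-methoxyphenyl)-3-methylidenepent-1-yn-1-yl]trimethylsilane
Product: 12 1-methoxy-4-(3-methylidenepent-4-yn-1-yl)benzene
Conditions: K2CO3 (cat.), MeOH, rt
Reagents that add atoms: none
Why: Methoxide-mediated protodesilylation of an alkynylsilane should free the terminal alkyne without touching the alkene or the aryl methyl ether.

Step 7
Reactants: 12 1-methoxy-4-(3-methylidenepent-4-yn-1-yl)benzene
Product: 15 triisopropyl{[5-(4-methoxyphenyl)-3-methylidenepent-1-yn-1-yl]oxy}silane, via lithium acetylide 13 (not isolated), via lithium ynolate 14 (not isolated)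
Conditions: LiN(SiMe3)2, THF, −78 °C; LiOOtBu (from tBuOOH and LiN(SiMe3)2), −78 → 0 °C; iPr3SiOTf, −78 °C; Et3N-deactivated silica
Reagents that add atoms: tert-butyl hydroperoxide (oxygen, delivered as its lithium salt), CC(C)(C)OO; triisopropylsilyl trifluoromethanesulfonate, CC(C)[Si](OS(=O)(=O)C(F)(F)F)(C(C)C)C(C)C
Why: In this Julia oxidation the acetylide attacks the electrophilic peroxide oxygen to give ynolate 14, which the hard silyl triflate should silylate on oxygen to give a chromatographically stable triisopropylsiloxy alkyne.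

Step 8
Reactants: 6 methyl (3S)-3-(2-ethoxy-4-oxocyclobut-2-en-1-yl)-3-phenylpropanoate; 15 triisopropyl{[5-(4-methoxyphenyl)-3-methylidenepent-1-yn-1-yl]oxy}silane
Product: 21 (4R)-5-ethoxy-8-[4-(4-methoxyphenyl)but-1-en-2-yl]-4-phenyl-7-[(triisopropylsilyl)oxy]chroman-2-one, via vinylketene 16 (not isolated), via vinylcyclobutenone 17 (not isolated), via dienylketene 18 (not isolated), via cyclohexadienone 19 (not isolated), via phenol ester 20 (not isolated)
Conditions: 15 (1.3 equiv), toluene, 80 °C then 110 °C; then PPTS (10 mol%), 4 Å sieves, 80 °C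
Reagents that add atoms: none
Why: Thermal 4π opening of 6 gives vinylketene 16, whose ketene C=C adds to the electron-rich alkyne 15 in a (2+2) cycloaddition (C8–C8a and C6–C7); vinylcyclobutenone 17 reopens to dienylketene 18, which undergoes 6π electrocyclisation (C4a–C8a) to dienone 19 and enolises to phenol 20, the Danheiser benzannulation of a cyclobutenone with a siloxyalkyne being the closest known reaction type. Ring A therefore closes by thermal 6π electrocyclisation followed by tautomerisation, and the lactone ring closes by acid-catalysed 6-exo-trig acyl substitution of the methyl ester by the C8a phenol with loss of methanol. No new stereocentre survives (the ring centres of 6, 17 and 19 all become sp2), and C4 should keep its configuration because the alkyl group of 6 rotates outward on opening, which holds its benzylic hydrogen away from the ketene and rules out a 1,5-hydrogen shift. The selectivity needed is regiochemical and is fixed by polarity: the alkyne carbon remote from oxygen bonds to the ketene carbonyl carbon, so the ketene oxygen ends as O1 between C8 and C4a with the siloxy group on C7 and the ethoxy group on C5, and since O1 is the only free phenol the lactone can close in one way only. The 1,1-disubstituted alkene carries the future acyl carbon without any benzylic leaving group, so the free phenol stage cannot shed an ortho-quinone methide.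

Step 9
Reactants: 21 (4R)-5-ethoxy-8-[4-(4-methoxyphenyl)but-1-en-2-yl]-4-phenyl-7-[(triisopropylsilyl)oxy]chroman-2-one
Product: 23 (4R)-5-ethoxy-8-[3-(4-methoxyphenyl)propanoyl]-4-phenyl-7-[(triisopropylsilyl)oxy]chroman-2-one, via diol 22 (not isolated)
Conditions: OsO4 (2 mol%), NaIO4 (4 equiv), 2,6-lutidine, dioxane/H2O 3:1, rt
Reagents that add atoms: osmium tetroxide, O=[Os](=O)(=O)=O; sodium periodate, [Na+].[O-]I(=O)(=O)=O
Why: Lemieux–Johnson cleavage should osmylate the only alkene at its exposed methylene terminus and cleave diol 22 in situ to the aryl ketone, while the lutidine buffer spares the silyl ether and the lactone.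

Step 10
Reactants: 23 (4R)-5-ethoxy-8-[3-(4-methoxyphenyl)propanoyl]-4-phenyl-7-[(triisopropylsilyl)oxy]chroman-2-one
Product: 24 (4R)-5-ethoxy-7-hydroxy-8-[3-(4-methoxyphenyl)propanoyl]-4-phenylchroman-2-one
Conditions: Bu4NF, AcOH (1:1), THF, 0 °C
Reagents that add atoms: none
Why: Fluoride-induced desilylation of the aryl silyl ether under acetic acid buffering should free the C7 phenol without opening the aryl lactone, and because the C5 oxygen is still capped the lactone has no second phenol to move to.

Step 11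
Reactants: 24 (4R)-5-ethoxy-7-hydroxy-8-[3-(4-methoxyphenyl)propanoyl]-4-phenylchroman-2-one
Product: 25 (4R)-5,7-dihydroxy-8-[3-(4-hydroxyphenyl)propanoyl]-4-phenylchroman-2-one
Conditions: BBr3 (6 equiv), CH2Cl2, −78 → 0 °C; ice-water quench
Reagents that add atoms: none
Why: Lewis acid-mediated aryl alkyl ether cleavage (boron coordination, then bromide attack on methyl and ethyl) should free both remaining phenols, and the lactone should stay on O1 because a direct acyl shift to the C5 oxygen is geometrically impossible and the cold, acidic quench avoids hydrolytic ring opening.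

**Compound list**
1 | 3-phenylglutaric anhydride (4-phenyloxane-2,6-dione) | O=C1CC(c2ccccc2)CC(=O)O1 | starting material
2 | (3R)-5-methoxy-5-oxo-3-phenylpentanoic acid | COC(=O)C[C@H](c1ccccc1)CC(=O)O | intermediate
3 | methyl (3S)-5-chloro-5-oxo-3-phenylpentanoate | COC(=O)C[C@H](c1ccccc1)CC(=O)Cl | intermediate
4 | ethoxyacetylene | CCOC#C | starting material
5 | methyl (3S)-5-oxo-3-phenylpent-4-enoate (ketene) | COC(=O)C[C@H](c1ccccc1)C=C=O | intermediate
6 | methyl (3S)-3-(2-ethoxy-4-oxocyclobut-2-en-1-yl)-3-phenylpropanoate (both ring epimers) | COC(=O)C[C@H](c1ccccc1)C1C(=O)C=C1OCC | intermediate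
7 | 4-(4-methoxyphenyl)butan-2-one | COc1ccc(CCC(C)=O)cc1 | starting material
8 | lithium 4-(4-methoxyphenyl)but-1-en-2-olate | [Li+].[O-]C(=C)CCc1ccc(OC)cc1 | intermediate
9 | 4-(4-methoxyphenyl)but-1-en-2-yl trifluoromethanesulfonate | C=C(CCc1ccc(OC)cc1)OS(=O)(=O)C(F)(F)F | intermediate
10 | ethynyltrimethylsilane | C#C[Si](C)(C)C | starting material
11 | [5-(4-methoxyphenyl)-3-methylidenepent-1-yn-1-yl]trimethylsilane | C=C(C#C[Si](C)(C)C)CCc1ccc(OC)cc1 | intermediate
12 | 1-methoxy-4-(3-methylidenepent-4-yn-1-yl)benzene | C=C(C#C)CCc1ccc(OC)cc1 | intermediate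
13 | lithium 5-(4-methoxyphenyl)-3-methylidenepent-1-yn-1-ide | [Li+].[C-]#CC(=C)CCc1ccc(OC)cc1 | intermediate
14 | lithium 5-(4-methoxyphenyl)-3-methylidenepent-1-yn-1-olate | [Li+].[O-]C#CC(=C)CCc1ccc(OC)cc1 | intermediate
15 | triisopropyl{[5-(4-methoxyphenyl)-3-methylidenepent-1-yn-1-yl]oxy}silane | CC(C)[Si](OC#CC(=C)CCc1ccc(OC)cc1)(C(C)C)C(C)C | intermediate
16 | methyl (3S,4Z)-5-ethoxy-7-oxo-3-phenylhepta-4,6-dienoate (vinylketene) | COC(=O)C[C@H](c1ccccc1)/C=C(OCC)/C=C=O | intermediate
17 | methyl (3S,4Z)-5-ethoxy-5-{3-[4-(4-methoxyphenyl)but-1-en-2-yl]-4-oxo-2-[(triisopropylsilyl)oxy]cyclobut-2-en-1-yl}-3-phenylpent-4-enoate (ring centre unassigned) | COC(=O)C[C@H](c1ccccc1)/C=C(OCC)/C1C(=O)C(C(=C)CCc2ccc(OC)cc2)=C1O[Si](C(C)C)(C(C)C)C(C)C | intermediate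
18 | methyl (3S,4Z,6E)-5-ethoxy-8-[4-(4-methoxyphenyl)but-1-en-2-yl]-9-oxo-3-phenyl-7-[(triisopropylsilyl)oxy]nona-4,6,8-trienoate (dienylketene) | COC(=O)C[C@H](c1ccccc1)/C=C(OCC)/C=C(O[Si](C(C)C)(C(C)C)C(C)C)\C(=C=O)C(=C)CCc1ccc(OC)cc1 | intermediate
19 | methyl (3S)-3-{2-ethoxy-5-[4-(4-methoxyphenyl)but-1-en-2-yl]-6-oxo-4-[(triisopropylsilyl)oxy]cyclohexa-2,4-dien-1-yl}-3-phenylpropanoate (ring centre unassigned) | COC(=O)C[C@H](c1ccccc1)C1C(=O)C(C(=C)CCc2ccc(OC)cc2)=C(O[Si](C(C)C)(C(C)C)C(C)C)C=C1OCC | intermediate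
20 | methyl (3R)-3-{6-ethoxy-2-hydroxy-3-[4-(4-methoxyphenyl)but-1-en-2-yl]-4-[(triisopropylsilyl)oxy]phenyl}-3-phenylpropanoate | COC(=O)C[C@H](c1ccccc1)c1c(OCC)cc(O[Si](C(C)C)(C(C)C)C(C)C)c(C(=C)CCc2ccc(OC)cc2)c1O | intermediate
21 | (4R)-5-ethoxy-8-[4-(4-methoxyphenyl)but-1-en-2-yl]-4-phenyl-7-[(triisopropylsilyl)oxy]chroman-2-one | O=C1C[C@H](c2ccccc2)c2c(OCC)cc(O[Si](C(C)C)(C(C)C)C(C)C)c(C(=C)CCc3ccc(OC)cc3)c2O1 | intermediate
22 | (4R)-8-[1,2-dihydroxy-4-(4-methoxyphenyl)butan-2-yl]-5-ethoxy-4-phenyl-7-[(triisopropylsilyl)oxy]chroman-2-one (carbinol centre unassigned) | O=C1C[C@H](c2ccccc2)c2c(OCC)cc(O[Si](C(C)C)(C(C)C)C(C)C)c(C(O)(CO)CCc3ccc(OC)cc3)c2O1 | intermediate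
23 | (4R)-5-ethoxy-8-[3-(4-methoxyphenyl)propanoyl]-4-phenyl-7-[(triisopropylsilyl)oxy]chroman-2-one | O=C1C[C@H](c2ccccc2)c2c(OCC)cc(O[Si](C(C)C)(C(C)C)C(C)C)c(C(=O)CCc3ccc(OC)cc3)c2O1 | intermediate
24 | (4R)-5-ethoxy-7-hydroxy-8-[3-(4-methoxyphenyl)propanoyl]-4-phenylchroman-2-one | O=C1C[C@H](c2ccccc2)c2c(OCC)cc(O)c(C(=O)CCc3ccc(OC)cc3)c2O1 | intermediate
25 | (4R)-5,7-dihydroxy-8-[3-(4-hydroxyphenyl)propanoyl]-4-phenylchroman-2-one | O=C1C[C@H](c2ccccc2)c2c(O)cc(O)c(C(=O)CCc3ccc(O)cc3)c2O1 | target

**Step count**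
Total steps: 11. Longest linear sequence: 8 (steps 4 to 11, from 4-(4-methoxyphenyl)butan-2-one); the other branch runs through steps 1 to 3 and then 8 to 11.

**Steps most likely to fail**

Step 8. The thermal cascade may stall at the phenol ester stage, and the acid then needed for ring closure may protonate the electron-rich 1,1-disubstituted alkene (cationic dimerisation) or loosen the silyl ether. The fallback sets out from 20, isolated after the thermal stage without acid. Hydrolysis of the methyl ester (LiOH, THF/H2O, 0 °C, then dilute HCl) should give (3R)-3-{6-ethoxy-2-hydroxy-3-[4-(4-methoxyphenyl)but-1-en-2-yl]-4-[(triisopropylsilyl)oxy]phenyl}-3-phenylpropanoic acid F1. This is closed by carbodiimide activation of the acid (iPrN=C=NiPr, DMAP cat., CH2Cl2, 0 °C), an acyl-activation lactonisation in place of acid-catalysed transesterification, and the route is rejoined at 21.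

Step 3. The aldoketene may condense with itself faster than it is trapped, and acid chloride 3 may exchange its ester and acid chloride termini through a cyclic acyloxonium ion, which would erode the enantiomeric purity. The fallback sets out from 2 and avoids the acid chloride. Acid 2 is activated in the presence of excess 4 with 2-chloro-1-methylpyridinium iodide and Et3N (CH2Cl2, rt), forming 2-{[(3S)-5-methoxy-5-oxo-3-phenylpentanoyl]oxy}-1-methylpyridin-1-ium iodide F2. This is dehydrohalogenated as it forms, so ketene 5 arises at a low stationary concentration and is trapped by 4, and the route is rejoined at 6.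

Step 7. Oxygen transfer to the conjugated acetylide may be incomplete, and the siloxy enyne may hydrolyse or lose silicon during isolation. The fallback sets out from 9 and replaces the silyl ynol ether by an ethyl ynol ether, which the final boron tribromide step removes as well.
- Sonogashira coupling of 9 with 4 (PdCl2(PPh3)2 cat., CuI cat., Et3N, THF, rt) should give 1-(5-ethoxy-3-methylidenepent-4-yn-1-yl)-4-methoxybenzene F3.
- Heated with 6 in toluene at 80 °C and then treated with PPTS, F3 should react with vinylketene 16 and pass through the ethoxy vinylcyclobutenone methyl (3S,4Z)-5-ethoxy-5-{2-ethoxy-3-[4-(4-methoxyphenyl)but-1-en-2-yl]-4-oxocyclobut-2-en-1-yl}-3-phenylpent-4-enoate F4, the dienylketene methyl (3S,4Z,6E)-5,7-diethoxy-8-[4-(4-methoxyphenyl)but-1-en-2-yl]-9-oxo-3-phenylnona-4,6,8-trienoate F5, the dienone methyl (3S)-3-{2,4-diethoxy-5-[4-(4-methoxyphenyl)but-1-en-2-yl]-6-oxocyclohexa-2,4-dien-1-yl}-3-phenylpropanoate F6 and the phenol ester methyl (3R)-3-{4,6-diethoxy-2-hydroxy-3-[4-(4-methoxyphenyl)but-1-en-2-yl]phenyl}-3-phenylpropanoate F7 to the lactone (4R)-5,7-diethoxy-8-[4-(4-methoxyphenyl)but-1-en-2-yl]-4-phenylchroman-2-one F8.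
- Cleavage with OsO4 (cat.) and NaIO4 as in step 9 would then lead through the diol (4R)-8-[1,2-dihydroxy-4-(4-methoxyphenyl)butan-2-yl]-5,7-diethoxy-4-phenylchroman-2-one F9 to the ketone (4R)-5,7-diethoxy-8-[3-(4-methoxyphenyl)propanoyl]-4-phenylchroman-2-one F10.
- BBr3 in CH2Cl2 then cleaves all three ethers, and the route is rejoined at 25.

Further compounds
F1 | step 8 | (3R)-3-{6-ethoxy-2-hydroxy-3-[4-(4-methoxyphenyl)but-1-en-2-yl]-4-[(triisopropylsilyl)oxy]phenyl}-3-phenylpropanoic acid | OC(=O)C[C@H](c1ccccc1)c1c(OCC)cc(O[Si](C(C)C)(C(C)C)C(C)C)c(C(=C)CCc2ccc(OC)cc2)c1O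
F2 | step 3 | 2-{[(3S)-5-methoxy-5-oxo-3-phenylpentanoyl]oxy}-1-methylpyridin-1-ium iodide | COC(=O)C[C@H](c1ccccc1)CC(=O)Oc1cccc[n+]1C.[I-]
F3 | step 7 | 1-(5-ethoxy-3-methylidenepent-4-yn-1-yl)-4-methoxybenzene | CCOC#CC(=C)CCc1ccc(OC)cc1
F4 | step 7 | methyl (3S,4Z)-5-ethoxy-5-{2-ethoxy-3-[4-(4-methoxyphenyl)but-1-en-2-yl]-4-oxocyclobut-2-en-1-yl}-3-phenylpent-4-enoate | COC(=O)C[C@H](c1ccccc1)/C=C(OCC)/C1C(=O)C(C(=C)CCc2ccc(OC)cc2)=C1OCC
F5 | step 7 | methyl (3S,4Z,6E)-5,7-diethoxy-8-[4-(4-methoxyphenyl)but-1-en-2-yl]-9-oxo-3-phenylnona-4,6,8-trienoate | COC(=O)C[C@H](c1ccccc1)/C=C(OCC)/C=C(OCC)\C(=C=O)C(=C)CCc1ccc(OC)cc1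
F6 | step 7 | methyl (3S)-3-{2,4-diethoxy-5-[4-(4-methoxyphenyl)but-1-en-2-yl]-6-oxocyclohexa-2,4-dien-1-yl}-3-phenylpropanoate | COC(=O)C[C@H](c1ccccc1)C1C(=O)C(C(=C)CCc2ccc(OC)cc2)=C(OCC)C=C1OCC
F7 | step 7 | methyl (3R)-3-{4,6-diethoxy-2-hydroxy-3-[4-(4-methoxyphenyl)but-1-en-2-yl]phenyl}-3-phenylpropanoate | COC(=O)C[C@H](c1ccccc1)c1c(OCC)cc(OCC)c(C(=C)CCc2ccc(OC)cc2)c1O
F8 | step 7 | (4R)-5,7-diethoxy-8-[4-(4-methoxyphenyl)but-1-en-2-yl]-4-phenylchroman-2-one | O=C1C[C@H](c2ccccc2)c2c(OCC)cc(OCC)c(C(=C)CCc3ccc(OC)cc3)c2O1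
F9 | step 7 | (4R)-8-[1,2-dihydroxy-4-(4-methoxyphenyl)butan-2-yl]-5,7-diethoxy-4-phenylchroman-2-one | O=C1C[C@H](c2ccccc2)c2c(OCC)cc(OCC)c(C(O)(CO)CCc3ccc(OC)cc3)c2O1
F10 | step 7 | (4R)-5,7-diethoxy-8-[3-(4-methoxyphenyl)propanoyl]-4-phenylchroman-2-one | O=C1C[C@H](c2ccccc2)c2c(OCC)cc(OCC)c(C(=O)CCc3ccc(OC)cc3)c2O1
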